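**Plan**

- Cuts: the dihydrofuran bonds C3–C3a and C7a–O1 go first, giving enol-trione 13 and hydroxy epoxide 18. Compound 13 is then cut at C7–prenyl, at the ring bond C3a–C4, at the two C7–acyl bonds and at the two C5–alkyl bonds, back to ethyl (S)-3-hydroxybutanoate; 18 is cut back to nerol.
- Enabling feature: the dihydrofuran (O1, C2, C3, C3a, C7a) fused to the six-membered ring is the cyclodehydrated adduct of the C4–C3a–C7a 1,3-dione (carbon nucleophile C3a, carbonyl C7a) with a terminal epoxide that already carries C2, C3 and the C1′ carbinol.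
- Forward: the carbocycle is closed by an intramolecular Claisen condensation (step 6), C7 is prenylated while C3a is masked as a silyl enol ether (steps 7 and 8), the epoxide is made in three steps, and the dihydrofuran is closed last (step 12).
- Stereochemistry: C5 comes from the carbinol of the hydroxybutanoate through two Fráter–Seebach alkylations (prenyl, then methyl). C7 is set by allylic alkylation anti to the C5 prenyl group under a chiral palladium catalyst. C2 and C1′ come from Sharpless epoxidation of nerol with D-(−)-diethyl tartrate, C2 being inverted once in the Payne step and retained afterwards.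

Key step: step 12

Remark: atom labels C2–C7a and C1′ are those of the target's 1-benzofuran core and side-chain carbinol; the enolised polyketones 8, 9, 10, 13 and 19 are drawn and named as one tautomer each, and their descriptors refer to that tautomer.

**Route**

Step 1
Reactants: 1 ethyl (3S)-3-hydroxybutanoate; 2 1-bromo-3-methylbut-2-ene (prenyl bromide)
Product: 3 ethyl (2S,3S)-3-hydroxy-2-(3-methylbut-2-en-1-yl)butanoate
Conditions: LiN(i-Pr)2 (2.2 equiv), THF, −78 to −20 °C; then 2, DMPU, −78 to 0 °C
Reagents that add atoms: none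
Why: Fráter–Seebach alkylation: the lithium-chelated alkoxide–enolate dianion should be alkylated by the allylic bromide on the face opposite the C3 methyl group, so the existing carbinol centre sets C2 as the 2,3-anti (2S,3S) isomer.

Step 2
Reactants: 3 ethyl (2S,3S)-3-hydroxy-2-(3-methylbut-2-en-1-yl)butanoate
Product: 4 ethyl (2R,3S)-3-hydroxy-2-methyl-2-(3-methylbut-2-en-1-yl)butanoate
Conditions: LiN(i-Pr)2 (2.2 equiv), THF, −78 to −20 °C; then MeI, DMPU, −78 to 0 °C
Reagents that add atoms: iodomethane, CI
Why: Second Fráter–Seebach alkylation: the now tetrasubstituted chelated enolate should again be attacked anti to the C3 methyl group, so introducing prenyl first and methyl second fixes the quaternary carbon (future C5) as 2R under control of the C3 carbinol.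

Step 3
Reactants: 4 ethyl (2R,3S)-3-hydroxy-2-methyl-2-(3-methylbut-2-en-1-yl)butanoate
Product: 5 ethyl (2R)-2-acetyl-2,5-dimethylhex-4-enoate
Conditions: Dess–Martin periodinane, CH2Cl2, 0 °C to rt
Reagents that add atoms: none
Why: Dess–Martin oxidation of the hindered secondary alcohol under neutral, non-enolising conditions; the quaternary centre cannot epimerise and no stereocentre is formed.

Step 4
Reactants: 5 ethyl (2R)-2-acetyl-2,5-dimethylhex-4-enoate; 6 N-methoxy-N,2-dimethylpropanamide
Product: 7 ethyl (2R)-2,6-dimethyl-2-(3-methylbut-2-en-1-yl)-3,5-dioxoheptanoate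
Conditions: LiN(i-Pr)2 (2.2 equiv), THF, −78 °C; then 6, −78 to 0 °C
Reagents that add atoms: none
Why: Claisen-type C-acylation of the only enolisable position (the acetyl CH3, future C7) by a Weinreb amide, whose chelated tetrahedral adduct should prevent over-addition; no stereocentre is formed.

Step 5
Reactants: 7 ethyl (2R)-2,6-dimethyl-2-(3-methylbut-2-en-1-yl)-3,5-dioxoheptanoate
Product: 8 ethyl (2R)-4-acetyl-2,6-dimethyl-2-(3-methylbut-2-en-1-yl)-3,5-dioxoheptanoate
Conditions: MgCl2, pyridine, AcCl, CH2Cl2, 0 °C to rt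
Reagents that add atoms: acetyl chloride, CC(Cl)=O
Why: Magnesium-mediated soft-enolisation C-acylation of a β-diketone: the chelated enolate should be acylated at the central carbon (future C7) to give the enolised triketone, the new acetyl group supplying C7a and C3a; no fixed stereocentre is formed.

Step 6
Reactants: 8 ethyl (2R)-4-acetyl-2,6-dimethyl-2-(3-methylbut-2-en-1-yl)-3,5-dioxoheptanoate
Product: 9 (4S)-3,5-dihydroxy-4-methyl-4-(3-methylbut-2-en-1-yl)-2-(2-methylpropanoyl)cyclohexa-2,5-dien-1-one
Conditions: LiN(i-Pr)2 (2.3 equiv), THF, −78 to 0 °C; then 1 M HCl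
Reagents that add atoms: none
Why: Intramolecular Claisen (Dieckmann-type) condensation: the dianion formed at the triketone and at the acetyl CH3 should attack the ester 6-exo-trig through the carbanion (not an enolate oxygen) to close the carbocycle, driven by formation of the fully enolised product; C5 is untouched.

Step 7
Reactants: 9 (4S)-3,5-dihydroxy-4-methyl-4-(3-methylbut-2-en-1-yl)-2-(2-methylpropanoyl)cyclohexa-2,5-dien-1-one
Product: 10 (4R)-3-hydroxy-4-methyl-4-(3-methylbut-2-en-1-yl)-2-(2-methylpropanoyl)-5-{[tri(propan-2-yl)silyl]oxy}cyclohexa-2,5-dien-1-one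
Conditions: TIPSCl, Et3N, CH2Cl2, 0 °C
Reagents that add atoms: chlorotri(propan-2-yl)silane, CC(C)[Si](Cl)(C(C)C)C(C)C
Why: O-silylation of the vinylogous acid at the enol oxygen not chelated to the isobutyryl carbonyl (C4–O), which masks C3a as the β-carbon of a vinylogous silyl ester and leaves C7 as the only acidic carbon; an O7a-silyl isomer would converge on the same 13, and no nucleophilic amine catalyst is used so that the acyl group does not migrate.

Step 8
Reactants: 10 (4R)-3-hydroxy-4-methyl-4-(3-methylbut-2-en-1-yl)-2-(2-methylpropanoyl)-5-{[tri(propan-2-yl)silyl]oxy}cyclohexa-2,5-dien-1-one; 11 3-methylbut-2-en-1-yl acetate (prenyl acetate)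
Product: 13 (2S,6S)-5-hydroxy-2-methyl-2,6-bis(3-methylbut-2-en-1-yl)-6-(2-methylpropanoyl)cyclohex-4-ene-1,3-dione, via silyl enol ether 12 (not isolated)
Conditions: Pd2(dba)3 (2.5 mol%), trans-N,N′-bis[2-(diphenylphosphino)benzoyl]cyclohexane-1,2-diamine (7.5 mol%, matched enantiomer), CH2Cl2, rt; then 1 M HCl, THF, 0 °C
Reagents that add atoms: none
Why: Tsuji–Trost allylic alkylation of a triacylmethane-type carbon acid under neutral conditions (acetate as the base): the stabilised enolate should attack the unsubstituted terminus of the 1,1-dimethylallyl palladium complex at C7, entering anti to the larger C5 substituent (prenyl) with the chiral diphosphine reinforcing that face (whichever enantiomer proves the matched one is taken), after which dilute acid hydrolyses the silyl enol ether and the minor C7 epimer is removed by chromatography.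

Step 9
Reactants: 14 nerol
Product: 15 [(2R,3S)-3-methyl-3-(4-methylpent-3-en-1-yl)oxiran-2-yl]methanol
Conditions: Ti(OiPr)4 (5 mol%), D-(−)-diethyl tartrate (6 mol%), t-BuOOH, 4 Å MS, CH2Cl2, −20 °C
Reagents that add atoms: tert-butyl hydroperoxide, CC(C)(C)OO
Why: Sharpless asymmetric epoxidation of the Z-allylic alcohol: the titanium–D-tartrate catalyst should deliver oxygen to the face that gives the (2R,3S)-epoxide, setting both future side-chain centres and leaving the isolated trisubstituted alkene alone.

Step 10
Reactants: 15 [(2R,3S)-3-methyl-3-(4-methylpent-3-en-1-yl)oxiran-2-yl]methanol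
Product: 16 (2S,3S)-3,7-dimethyloct-6-ene-1,2,3-triol
Conditions: NaOH (0.5 M), t-BuOH/H2O, 70 °C
Reagents that add atoms: water, O
Why: Payne rearrangement–opening: the C1 alkoxide should open the epoxide at C2 with inversion and hydroxide then attacks the terminal epoxide at C1, so C2 is inverted once and C3 retained to give the (2S,3S)-triol (direct hydroxide attack at C2 would lead to the same isomer).

Step 11
Reactants: 16 (2S,3S)-3,7-dimethyloct-6-ene-1,2,3-triol
Product: 18 (2S)-6-methyl-2-[(2S)-oxiran-2-yl]hept-5-en-2-ol, via primary tosylate 17 (not isolated)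
Conditions: TsCl, Et3N, Bu2SnO (2 mol%), CH2Cl2, 0 °C; then K2CO3, MeOH, 0 °C
Reagents that add atoms: none
Why: Tin-acetal-catalysed selective tosylation of the primary hydroxyl followed by intramolecular Williamson displacement (3-exo-tet) by the C2 alkoxide, which breaks no bond at either stereocentre; cold, brief base treatment is used so that the product does not drift back by Payne rearrangement.

Step 12
Reactants: 13 (2S,6S)-5-hydroxy-2-methyl-2,6-bis(3-methylbut-2-en-1-yl)-6-(2-methylpropanoyl)cyclohex-4-ene-1,3-dione; 18 (2S)-6-methyl-2-[(2S)-oxiran-2-yl]hept-5-en-2-ol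
Product: 20 (2S,5S,7S)-2-[(2S)-2-hydroxy-6-methylhept-5-en-2-yl]-5-methyl-5,7-bis(3-methylbut-2-en-1-yl)-7-(2-methylpropanoyl)-2,3,5,7-tetrahydro-1-benzofuran-4,6-dione (CNP0250451.1), via hydroxyalkyl trione 19 (not isolated)
Conditions: Cs2CO3 (0.2 equiv), LiClO4 (1 equiv), CF3CH2OH, 50 °C; then camphorsulfonic acid (cat.), 4 Å MS, CH2Cl2, rt
Reagents that add atoms: none
Why: The caesium enolate of 13, present only in a catalytic amount, should open 18 at its unsubstituted carbon in an SN2 step assisted by Li+ and the hydrogen-bonding fluoro alcohol (C3–C3a); the alkoxide is protonated at once by solvent and by further 13, so the medium stays non-basic and the retro-Claisen-prone triacyl carbon C7 is spared. Acid then closes the ring by 5-exo-trig addition of the C2 hydroxyl to the C7a carbonyl and dehydration of the hemiketal to the vinylogous ester (C7a–O1). The closest known reaction type is C-alkylation of cyclic 1,3-dione enolates with terminal epoxides followed by cyclodehydration to 2-substituted 2,3-dihydrofurans fused to an enone. No stereocentre is created: the C2–O bond of 18 is never broken, so C2 and C1′ are carried over, and C5 and C7 are not enolisable. C- over O-alkylation should be favoured by the protic medium that solvates the enolate oxygens, and attack at CH2 over CH by the neighbouring fully substituted carbinol. Closure on C7a and not C4, and by the secondary and not the tertiary hydroxyl, rests on the higher electrophilicity of the carbonyl next to the diacyl-substituted C7, on the five- over six-membered ring preference, and on acid-mediated equilibration toward the isomer in which C7 no longer carries three carbonyl groups.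

**Compound list**

1 | ethyl (3S)-3-hydroxybutanoate | CCOC(=O)C[C@H](C)O | starting material
2 | 1-bromo-3-methylbut-2-ene (prenyl bromide) | CC(C)=CCBr | starting material
3 | ethyl (2S,3S)-3-hydroxy-2-(3-methylbut-2-en-1-yl)butanoate | CCOC(=O)[C@@H](CC=C(C)C)[C@H](C)O | intermediate
4 | ethyl (2R,3S)-3-hydroxy-2-methyl-2-(3-methylbut-2-en-1-yl)butanoate | CCOC(=O)[C@](C)(CC=C(C)C)[C@H](C)O | intermediate
5 | ethyl (2R)-2-acetyl-2,5-dimethylhex-4-enoate | CCOC(=O)[C@](C)(CC=C(C)C)C(C)=O | intermediate
6 | N-methoxy-N,2-dimethylpropanamide | CON(C)C(=O)C(C)C | starting material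
7 | ethyl (2R)-2,6-dimethyl-2-(3-methylbut-2-en-1-yl)-3,5-dioxoheptanoate | CCOC(=O)[C@](C)(CC=C(C)C)C(=O)CC(=O)C(C)C | intermediate
8 | ethyl (2R)-4-acetyl-2,6-dimethyl-2-(3-methylbut-2-en-1-yl)-3,5-dioxoheptanoate (C4 enolised, no fixed configuration) | CCOC(=O)[C@](C)(CC=C(C)C)C(=O)C(C(C)=O)C(=O)C(C)C | intermediate
9 | (4S)-3,5-dihydroxy-4-methyl-4-(3-methylbut-2-en-1-yl)-2-(2-methylpropanoyl)cyclohexa-2,5-dien-1-one | CC(C)C(=O)C1=C(O)[C@@](C)(CC=C(C)C)C(O)=CC1=O | intermediate
10 | (4R)-3-hydroxy-4-methyl-4-(3-methylbut-2-en-1-yl)-2-(2-methylpropanoyl)-5-{[tri(propan-2-yl)silyl]oxy}cyclohexa-2,5-dien-1-one | CC(C)C(=O)C1=C(O)[C@@](C)(CC=C(C)C)C(O[Si](C(C)C)(C(C)C)C(C)C)=CC1=O | intermediate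
11 | 3-methylbut-2-en-1-yl acetate (prenyl acetate) | CC(C)=CCOC(C)=O | starting material
12 | (2R,6S)-6-methyl-2,6-bis(3-methylbut-2-en-1-yl)-2-(2-methylpropanoyl)-5-{[tri(propan-2-yl)silyl]oxy}cyclohex-4-ene-1,3-dione | C1=C(O[Si](C(C)C)(C(C)C)C(C)C)[C@](C)(CC=C(C)C)C(=O)[C@](CC=C(C)C)(C(=O)C(C)C)C1=O | intermediate
13 | (2S,6S)-5-hydroxy-2-methyl-2,6-bis(3-methylbut-2-en-1-yl)-6-(2-methylpropanoyl)cyclohex-4-ene-1,3-dione | C1=C(O)[C@@](CC=C(C)C)(C(=O)C(C)C)C(=O)[C@@](C)(CC=C(C)C)C1=O | intermediate
14 | nerol, (2Z)-3,7-dimethylocta-2,6-dien-1-ol | CC(C)=CCC/C(C)=C\CO | starting material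
15 | [(2R,3S)-3-methyl-3-(4-methylpent-3-en-1-yl)oxiran-2-yl]methanol | CC(C)=CCC[C@]1(C)O[C@@H]1CO | intermediate
16 | (2S,3S)-3,7-dimethyloct-6-ene-1,2,3-triol | CC(C)=CCC[C@](C)(O)[C@@H](O)CO | intermediate
17 | (2S,3S)-2,3-dihydroxy-3,7-dimethyloct-6-en-1-yl 4-methylbenzenesulfonate | CC(C)=CCC[C@](C)(O)[C@@H](O)COS(=O)(=O)c1ccc(C)cc1 | intermediate
18 | (2S)-6-methyl-2-[(2S)-oxiran-2-yl]hept-5-en-2-ol | CC(C)=CCC[C@](C)(O)[C@@H]1CO1 | intermediate
19 | (2S,6S)-4-[(2S,3S)-2,3-dihydroxy-3,7-dimethyloct-6-en-1-yl]-5-hydroxy-2-methyl-2,6-bis(3-methylbut-2-en-1-yl)-6-(2-methylpropanoyl)cyclohex-4-ene-1,3-dione | CC(C)=CCC[C@](C)(O)[C@@H](O)CC1=C(O)[C@@](CC=C(C)C)(C(=O)C(C)C)C(=O)[C@@](C)(CC=C(C)C)C1=O | intermediate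
20 | (2S,5S,7S)-2-[(2S)-2-hydroxy-6-methylhept-5-en-2-yl]-5-methyl-5,7-bis(3-methylbut-2-en-1-yl)-7-(2-methylpropanoyl)-2,3,5,7-tetrahydro-1-benzofuran-4,6-dione (CNP0250451.1) | CC(C)=CCC[C@](C)(O)[C@@H]1CC2=C(O1)[C@@](CC=C(C)C)(C(=O)C(C)C)C(=O)[C@@](C)(CC=C(C)C)C2=O | target

**Step count**

Total: 12 steps. Longest linear sequence: 9 steps (steps 1–8 and 12).

**Steps most likely to fail**

1. Step 12. What may go wrong: O-alkylation of the ambident dione enolate and slow opening of the hindered epoxide. Fallback: the acid cyclodehydration is kept, but the C3–C3a bond is made by displacing a soft leaving group. It sets out from 16 and 13 and comes back at 20. Triol 16 is tosylated as in step 11 and 17 is isolated. Both remaining hydroxyls are silylated (TESOTf, 2,6-lutidine) to give the bis(triethylsilyl) ether F1. Finkelstein exchange (NaI, acetone, reflux) should give the primary iodide F2. C-alkylation of the caesium enolate of 13 (Cs2CO3, DMF, 40 °C) should give the C3a-alkylated trione F3, the soft iodide favouring carbon. Camphorsulfonic acid in wet CH2Cl2/MeOH then removes both silyl groups and effects the same closure on C7a to give 20.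

2. Step 8. What may go wrong: attack at the substituted terminus of the 1,1-dimethylallyl palladium complex (reverse prenyl) and weak discrimination between the two faces of C7. Fallback: it sets out from 10 and comes back at 12. The same catalyst (ligand of the required handedness) with allyl acetate cannot give a branched isomer and uses the electrophile for which ligand-controlled alkylation of cyclic β-dicarbonyl enolates is best established. It should give the C7-allyl compound F4, whose epimers are separated. Cross-metathesis with 2-methylbut-2-ene (second-generation Grubbs catalyst, (H2IMes)(PCy3)Cl2Ru=CHPh, CH2Cl2, 40 °C) then turns allyl into prenyl to give 12, which is desilylated to 13 as in step 8.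

3. Step 7. What may go wrong: silylation at a chelated enol oxygen, or migration or loss of the silyl group on handling, which would unmask C3a for prenylation. Fallback: no protecting group; it sets out from 9 and 18 and comes back at 20. Compound 9 is annulated with 18 under the conditions of step 12, C3a being by far its most nucleophilic carbon, to give the 7-unsubstituted dihydrofuranone F5. The C7 prenyl group is then introduced last with 11 under catalysis by Pd2(dba)3 and (1R,2R)-N,N′-bis[2-(diphenylphosphino)benzoyl]cyclohexane-1,2-diamine, C7 being by then the only enolisable carbon. The price is a less secure choice between C7a and C4 in the ring closure, because C7 is still enolisable at that stage.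

Further compounds
F1 | step 12 | (2S,3S)-3,7-dimethyl-2,3-bis[(triethylsilyl)oxy]oct-6-en-1-yl 4-methylbenzenesulfonate | CC(C)=CCC[C@](C)(O[Si](CC)(CC)CC)[C@@H](O[Si](CC)(CC)CC)COS(=O)(=O)c1ccc(C)cc1
F2 | step 12 | (6S,7R)-8-iodo-2,6-dimethyl-6,7-bis[(triethylsilyl)oxy]oct-2-ene | CC(C)=CCC[C@](C)(O[Si](CC)(CC)CC)[C@@H](O[Si](CC)(CC)CC)CI
F3 | step 12 | (2S,6S)-4-{(2S,3S)-3,7-dimethyl-2,3-bis[(triethylsilyl)oxy]oct-6-en-1-yl}-5-hydroxy-2-methyl-2,6-bis(3-methylbut-2-en-1-yl)-6-(2-methylpropanoyl)cyclohex-4-ene-1,3-dione | CC(C)=CCC[C@](C)(O[Si](CC)(CC)CC)[C@@H](O[Si](CC)(CC)CC)CC1=C(O)[C@@](CC=C(C)C)(C(=O)C(C)C)C(=O)[C@@](C)(CC=C(C)C)C1=O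
F4 | step 8 | (2R,6S)-6-methyl-6-(3-methylbut-2-en-1-yl)-2-(2-methylpropanoyl)-2-(prop-2-en-1-yl)-5-{[tri(propan-2-yl)silyl]oxy}cyclohex-4-ene-1,3-dione | C1=C(O[Si](C(C)C)(C(C)C)C(C)C)[C@](C)(CC=C(C)C)C(=O)[C@](CC=C)(C(=O)C(C)C)C1=O
F5 | step 7 | (2S,5R)-6-hydroxy-2-[(2S)-2-hydroxy-6-methylhept-5-en-2-yl]-5-methyl-5-(3-methylbut-2-en-1-yl)-7-(2-methylpropanoyl)-3,5-dihydro-1-benzofuran-4(2H)-one (20 without the C7 prenyl group, same spatial arrangement at C5) | CC(C)=CCC[C@](C)(O)[C@@H]1CC2=C(O1)C(C(=O)C(C)C)=C(O)[C@@](C)(CC=C(C)C)C2=O
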